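## Analysis of the target

The target 27 is a cis-fused bicyclic α-methylene-γ-butyrolactone. Atom labels used throughout: ring A is the cyclohexene C1–C6, where C1 carries the methacrylate oxygen, C2=C3 is a tetrasubstituted alkene, C4 is a methylene, C5 carries the lactone oxygen and C6 is the ring-fusion carbon. C2 bears the side chain C1′–C4′ (methyl on C1′, hydroxyl on C4′) and C3 bears the hydroxymethyl carbon C10. Ring B is the lactone O5–C7(=O)–C8(=C9H2)–C6–C5.

Three of the four stereocentres are contiguous on ring A: C5 (R) and C6 (R) hold the C5–O and C6–C8 bonds cis, and the C1–O bond (C1, S) is trans to C6–C8. The fourth, C1′ (S), lies outside the ring, one bond from C2, with no rigid link to the others.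

The sensitive groups are the exocyclic C8=C9 enoate (Michael acceptor, easily hydrogenated), the allylic methacrylate (reducible, polymerisable, ionisable) and the two primary alcohols at C10 and C4′. In late intermediates a free C1 hydroxyl lies γ to C7 and could take over the lactone under base.

The synthesis is hard for two reasons. The fully substituted C2=C3 alkene is flanked by the oxygenated C1 and the acyclic stereocentre C1′. The two acrylate units rule out hydrogenation and strong base at the end, which fixes the order of events.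

The strategy rests on one feature: C2 is the only carbon between C1 and C3. Removing it leaves a cis-fused cyclopentene lactone with a C1=C3 alkene, a bicycle that is short to make by Claisen chirality transfer. C2 can therefore be inserted last as a carbene carbon, in a step that also oxidises C1 and leaves a bromide on C2 for the side chain.

## Retrosynthetic reasoning

**27 ⇒ 26 ⇒ 24 + 25.** The two O–Si bonds and the C1–O acyl bond are cut first. The methacrylate tolerates neither enolate chemistry nor hydrogenation, so it is introduced from anhydride 25 onto alcohol 24 only after both are finished. One fluoride treatment of 26 then frees C10–OH and C4′–OH.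

**24 ⇒ 21.** The C8=C9 bond is cut next. The methylene lactone would not survive the hydrogenation that sets C1′, so C9 is added to the saturated lactone 21 by aminomethylation and elimination (via 22 and 23). The forward step must enolise C8 in the presence of the free C1 hydroxyl.

**21 ⇒ 20.** C1′ is traced back to an alkene that the C1 hydroxyl can direct a hydrogenation onto. Of the two possible alkenes the E-trisubstituted C1′=C2′ bond of 20 is chosen. The metal held by the pseudoaxial C1–OH reaches the twisted alkene only when the distal alkene carbon lies on the hydroxyl face. With C2′ as that carbon, hydrogen enters C1′ from the C1 side and gives the S configuration. The 1,1-disubstituted isomer would place the future methyl group on the hydroxyl face and lead to the C1′ epimer.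

**20 ⇒ 13 + 19.** The C2–C1′ bond is cut between two sp2 carbons. The vinyl bromide of 13 is the handle left by the ring expansion, and alkenylboronate 19 brings C1′–C4′ with the alkene geometry already fixed. The coupling must tolerate the free C1–OH, which is needed in the next step, and the lactone.

**13 ⇒ 12 (key disconnection).** C2 is removed from ring A: the C1–O bond is cut and the C1–C3 bond restored. This leads back to the gem-dibromocyclopropane 12, in which the future C2 bridges C1 and C3 of a bicyclic lactone. No other cut turns a six-membered ring with four different substituent types into a five-membered ring with two stereocentres. The forward step has to ionise one bromide, open the three-membered ring and trap the allyl cation at C1 from the face opposite C8.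

**12 ⇒ 10 ⇒ 8 + 9.** The O5–C7 lactone bond is opened to the dimethylamide and silyl ether of 10, and the two cyclopropane bonds C1–C2 and C2–C3 are cut back to cyclopentene 8 and bromoform 9. The carbene is added at the amide stage because a tertiary amide survives the concentrated hydroxide that generates it, whereas a γ-lactone might not. The lactone is closed afterwards under acid via 11.

**8 ⇒ 6.** The C6–C8 bond is cut as a [3,3] shift. The tertiary allylic alcohol 6, through its ketene N,O-acetal 7, passes the configuration of the C3–O bond to C6 and moves the alkene to C1=C3. This sets the cis relation of C6–C8 and C5–O without an external chiral reagent.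

**6 ⇒ 5 ⇒ 1 + 2.** The C3–C10 bond is cut to enone 1, which supplies C5 in the correct absolute configuration, and a hydroxymethyl carbanion equivalent. A lithiated silyloxymethyl anion would collapse by retro-Brook rearrangement, so the carbon is delivered as the silylmethyl Grignard reagent 3 made from 2. The C–Si bond of adduct 4 is then oxidised to diol 5 and the primary hydroxyl silylated.

**19 ⇒ 17 ⇒ 15 ⇒ 14.** The C–B bond goes back to the E iodide 17 and this to the internal alkyne 15 (via 16 and 18). Syn hydrometalation of the silyl ether of pent-3-yn-1-ol 14 fixes both the position of the metal (on the methyl-bearing carbon) and the geometry.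

## Alternatives that were turned down

**Alternative 1:** Disconnection of the C6–C8 bond by radical cyclisation. A C6 xanthate carrying a C5 propargyl ether (A1) would be reduced with a tin hydride. The C6 radical closes 5-exo-dig onto the internal alkyne carbon and gives the cis-fused 3-methylenetetrahydrofuran A2.
- In its favour: the radical is planar, so both C6 epimers converge; the five-membered closure enforces cis fusion; C9 arrives as the exocyclic methylene without enolate chemistry, which is better than steps 12 of the chosen route.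
- Against it: A2 is an ether, and C7 must later be oxidised to the lactone carbonyl in competition with C10, C1 and C4, all allylic and two of them also α to oxygen. A1 needs oxygen at C1, C5 and C6, one more than the target, and a complete ring A with C1′ already set.
- Comparison: the alternative leaves the tetrasubstituted alkene, C1 and C1′ unsolved, whereas the chosen ring expansion builds ring A and its oxidation pattern in one step.

**Alternative 2:** Disconnection of the C1–C6 bond by an intramolecular Stetter reaction. A carbene catalyst would convert the E-enal A3 into an acyl anion equivalent that adds to C6 of the tethered butenolide and gives the enone lactone A4.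
- In its favour: ring A and the ring fusion are formed together, and C1′ can be bought as part of an acyclic chiral-pool chain. On C1′ this is stronger than the chosen route, which relies on a directed hydrogenation.
- Against it: an α,β-unsaturated aldehyde under carbene catalysis is diverted into homoenolate pathways. The tetrasubstituted E-enal is hindered and can isomerise. The γ-hydrogen at C5 of the butenolide is acidic, so C5 can epimerise under the basic conditions. A4 is a C1 ketone whose reduction from the convex face would give the C1 epimer.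
- Comparison: the chosen route sets C1 directly in the correct sense and starts from a five-membered ring whose stereocentres are secure.

**Alternative 3:** Disconnection of O5–C7 and C7–C8 by palladium-catalysed cyclocarbonylation (PdCl2, PPh3, SnCl2 under CO). The cis-ethynyl carbinol A5 would give the bis-silyl ether A6, one deprotection from 27.
- In its favour: the α-methylene lactone is made in a single operation without an enolate, which is shorter than steps 3, 5 and 12 together.
- Against it: A5 already holds all of ring A with four stereocentres, and an acetylide opening of an epoxide would give the trans, not the cis, arrangement at C5/C6. The C1 allylic methacrylate is exposed to zerovalent palladium formed under CO (π-allyl ionisation) and to the Lewis-acidic tin salt.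
- Comparison: the difficult part, the substituted cyclohexene, is only postponed, whereas the chosen strategy solves it at the start.

Key step: step 6

Remark on the chemistry: 1, 2, 9, 14 and 25 are assumed to be purchased; the configuration at C8 in 22 and 23 is left open because C8 becomes trigonal in 24.

## Route

Step 1
Reactants: 1 (4R)-4-{[tert-butyl(dimethyl)silyl]oxy}cyclopent-2-en-1-one; 2 (chloromethyl)dimethyl(propan-2-yloxy)silane
Product: 5 (1S,4R)-4-{[tert-butyl(dimethyl)silyl]oxy}-1-(hydroxymethyl)cyclopent-2-en-1-ol, via silylmethyl Grignard reagent 3 (not isolated), via β-hydroxysilane adduct 4 (not isolated)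
Conditions: 2, Mg, THF, rt; add 1, THF, −78 → 0 °C; aq. NH4Cl; then KF, KHCO3, 30% H2O2, THF/MeOH, rt
Reagents that add atoms: hydrogen peroxide, OO
Why: Nucleophilic hydroxymethylation with the silylmethyl Grignard reagent followed by Tamao oxidation of the C–Si bond with retention. The weakly basic Grignard reagent adds 1,2 to the enone from the face opposite the C5 silyl ether, so the tertiary hydroxyl at C3 is cis to C5–O.

Step 2
Reactants: 5 (1S,4R)-4-{[tert-butyl(dimethyl)silyl]oxy}-1-(hydroxymethyl)cyclopent-2-en-1-ol
Product: 6 (1S,4R)-4-{[tert-butyl(dimethyl)silyl]oxy}-1-({[tert-butyl(diphenyl)silyl]oxy}methyl)cyclopent-2-en-1-ol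
Conditions: TBDPSCl, imidazole, CH2Cl2, 0 °C → rt
Reagents that add atoms: tert-butyl(chloro)diphenylsilane, CC(C)(C)[Si](Cl)(c1ccccc1)c1ccccc1
Why: Selective silylation of the primary hydroxyl of a primary/tertiary diol; the acid-stable TBDPS group is chosen so that the secondary TBS ether can later be removed in its presence.

Step 3
Reactants: 6 (1S,4R)-4-{[tert-butyl(dimethyl)silyl]oxy}-1-({[tert-butyl(diphenyl)silyl]oxy}methyl)cyclopent-2-en-1-ol
Product: 8 2-[(1S,5R)-5-{[tert-butyl(dimethyl)silyl]oxy}-3-({[tert-butyl(diphenyl)silyl]oxy}methyl)cyclopent-2-en-1-yl]-N,N-dimethylacetamide, via ketene N,O-acetal 7 (not isolated)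
Conditions: MeC(OMe)2NMe2 (5 equiv), xylene, 140 °C, sealed tube
Reagents that add atoms: 1,1-dimethoxy-N,N-dimethylethanamine, CC(OC)(OC)N(C)C
Why: Eschenmoser–Claisen rearrangement: acetal exchange gives 7, whose suprafacial [3,3] shift carries the acetamide carbon from the C3–O face to C6, so C6–C8 ends cis to C5–O and the alkene moves to C1=C3. The neutral conditions suit a tertiary allylic alcohol, and the amide is chosen because it survives the hydroxide of step 4.

Step 4
Reactants: 8 2-[(1S,5R)-5-{[tert-butyl(dimethyl)silyl]oxy}-3-({[tert-butyl(diphenyl)silyl]oxy}methyl)cyclopent-2-en-1-yl]-N,N-dimethylacetamide; 9 bromoform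
Product: 10 2-[(1S,2S,3R,5R)-6,6-dibromo-3-{[tert-butyl(dimethyl)silyl]oxy}-5-({[tert-butyl(diphenyl)silyl]oxy}methyl)bicyclo[3.1.0]hexan-2-yl]-N,N-dimethylacetamide (CBr2 bridge anti to the C2 and C3 substituents)
Conditions: CHBr3, 50% aq. NaOH, BnEt3NCl (cat.), CH2Cl2, 0 °C → rt
Reagents that add atoms: none
Why: Phase-transfer dibromocyclopropanation (Makosza conditions): the electrophilic carbene from 9 adds to the electron-rich trisubstituted C1=C3 alkene on the face opposite the C6 arm and the C5 silyl ether. Amide and silyl ethers are inert to the two-phase hydroxide.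

Step 5
Reactants: 10 2-[(1S,2S,3R,5R)-6,6-dibromo-3-{[tert-butyl(dimethyl)silyl]oxy}-5-({[tert-butyl(diphenyl)silyl]oxy}methyl)bicyclo[3.1.0]hexan-2-yl]-N,N-dimethylacetamide
Product: 12 gem-dibromocyclopropane lactone: 6,6-dibromo-5-({[tert-butyl(diphenyl)silyl]oxy}methyl)bicyclo[3.1.0]hexane with a γ-lactone cis-fused across C2–C3 (C3–O–C(=O)–CH2–C2), lactone anti to the CBr2 bridge, via hydroxy amide 11 (not isolated)
Conditions: 1 M aq. HCl/THF (1:2), rt → 40 °C
Reagents that add atoms: none
Why: Acid cleaves the secondary TBS ether; the freed C5 hydroxyl is cis to the acetamide arm and lactonises by intramolecular amide alcoholysis, driven by protonation of the released amine. The primary TBDPS ether is far more acid-stable, and without silver the dibromocyclopropane should not ionise at this temperature.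

Step 6
Reactants: 12 gem-dibromocyclopropane lactone
Product: 13 (3aS,4S,7aR)-5-bromo-6-({[tert-butyl(diphenyl)silyl]oxy}methyl)-4-hydroxy-3a,4,7,7a-tetrahydro-1-benzofuran-2(3H)-one
Conditions: AgClO4 (3 equiv), CaCO3, acetone/H2O (4:1), 0 °C → rt, dark
Reagents that add atoms: water, O
Why: AgClO4 removes the endo bromide (syn to the five-membered ring) while the C1–C3 bond opens in a two-electron disrotatory electrocyclic process (Woodward–Hoffmann–DePuy rule), the only sense of rotation that gives a cis allyl cation inside a ring; the closest known reaction type is the silver-assisted ring expansion of ring-fused gem-dihalocyclopropanes with capture of the 2-haloallyl cation by the solvent. Six-membered ring A is closed by this ring expansion, that is by cleavage of the bond shared by the three- and five-membered rings and not by a bond-forming cyclisation, and C2 emerges as a vinyl bromide. The cation spans C1–C2–C3 and water must choose C1: C3 is fully substituted, shielded by the CH2OTBDPS group and inductively deactivated by its β-oxygen, and attack at C1 leaves the more stable tetrasubstituted C2=C3 bromoalkene. The one new stereocentre, C1, is controlled by the cis-fused lactone: C8 on C6 covers the lower face of the planar cation, so water enters anti to the C6–C8 bond and C1–O ends trans to it. CaCO3 takes up the HClO4 released, so the kinetic alcohol is not re-ionised and the silyl ether and lactone do not meet strong acid. The allylic bromide from a premature thermal opening of 12 would enter the same cation, so the step tolerates an impure precursor.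

Step 7
Reactants: 14 pent-3-yn-1-ol
Product: 15 tert-butyl(dimethyl)(pent-3-yn-1-yloxy)silane
Conditions: TBSCl, imidazole, CH2Cl2, rt
Reagents that add atoms: tert-butyl(chloro)dimethylsilane, CC(C)(C)[Si](C)(C)Cl
Why: Standard silylation of a primary alcohol; the TBS ether is inert to the organometallic steps that follow.

Step 8
Reactants: 15 tert-butyl(dimethyl)(pent-3-yn-1-yloxy)silane
Product: 17 tert-butyl{[(3E)-4-iodopent-3-en-1-yl]oxy}dimethylsilane, via alkenylzirconocene chloride 16 (not isolated)
Conditions: Cp2Zr(H)Cl (2 equiv), THF, 50 °C; then I2, THF, 0 °C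
Reagents that add atoms: iodine, II
Why: Hydrozirconation with excess Cp2Zr(H)Cl under equilibrating conditions places zirconium on the less hindered, methyl-bearing alkyne carbon by syn addition. Iodinolysis occurs with retention, giving the iodide with iodine trans to the chain.

Step 9
Reactants: 17 tert-butyl{[(3E)-4-iodopent-3-en-1-yl]oxy}dimethylsilane
Product: 19 tert-butyl(dimethyl){[(3Z)-4-(4,4,5,5-tetramethyl-1,3,2-dioxaborolan-2-yl)pent-3-en-1-yl]oxy}silane (boron trans to the chain), via alkenyllithium 18 (not isolated)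
Conditions: t-BuLi (2.1 equiv), Et2O, −78 °C; then i-PrOBpin, −78 °C → rt
Reagents that add atoms: 2-(propan-2-yloxy)-4,4,5,5-tetramethyl-1,3,2-dioxaborolane, CC(C)OB1OC(C)(C)C(C)(C)O1
Why: Iodine–lithium exchange and borylation of the alkenyllithium both proceed with retention of alkene geometry.

Step 10
Reactants: 13 (3aS,4S,7aR)-5-bromo-6-({[tert-butyl(diphenyl)silyl]oxy}methyl)-4-hydroxy-3a,4,7,7a-tetrahydro-1-benzofuran-2(3H)-one; 19 tert-butyl(dimethyl){[(3Z)-4-(4,4,5,5-tetramethyl-1,3,2-dioxaborolan-2-yl)pent-3-en-1-yl]oxy}silane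
Product: 20 (3aS,4S,7aR)-5-[(2E)-5-{[tert-butyl(dimethyl)silyl]oxy}pent-2-en-2-yl]-6-({[tert-butyl(diphenyl)silyl]oxy}methyl)-4-hydroxy-3a,4,7,7a-tetrahydro-1-benzofuran-2(3H)-one
Conditions: Pd(OAc)2 (5 mol %), SPhos (10 mol %), K3PO4, THF/H2O (10:1), 50 °C
Reagents that add atoms: none
Why: Suzuki–Miyaura coupling forms C2–C1′ with retention of both alkene geometries; the electron-rich biarylphosphine is chosen for the hindered tetrasubstituted bromide. The free C1 hydroxyl is tolerated and the mild phosphate base should spare the lactone.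

Step 11
Reactants: 20 (3aS,4S,7aR)-5-[(2E)-5-{[tert-butyl(dimethyl)silyl]oxy}pent-2-en-2-yl]-6-({[tert-butyl(diphenyl)silyl]oxy}methyl)-4-hydroxy-3a,4,7,7a-tetrahydro-1-benzofuran-2(3H)-one
Product: 21 (3aS,4S,7aR)-5-[(2S)-5-{[tert-butyl(dimethyl)silyl]oxy}pentan-2-yl]-6-({[tert-butyl(diphenyl)silyl]oxy}methyl)-4-hydroxy-3a,4,7,7a-tetrahydro-1-benzofuran-2(3H)-one
Conditions: [Rh(nbd)(dppb)]BF4 (15 mol %), H2 (60 atm), CH2Cl2, rt
Reagents that add atoms: none
Why: Hydroxyl-directed hydrogenation with a cationic monovalent rhodium diphosphine complex: the C1 hydroxyl (pseudoaxial, to avoid A(1,2) strain with the C2 substituent) binds rhodium, and the twisted C1′=C2′ bond can chelate only with C2′ on the hydroxyl face. Both hydrogens then arrive from the C1 side, and C1′ forms with the chain syn and the methyl anti to the C1–O face, which is the S configuration. The tetrasubstituted C2=C3 bond is not reduced by this catalyst class, which is why it is preferred to [Ir(cod)(PCy3)(py)]PF6.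

Step 12
Reactants: 21 (3aS,4S,7aR)-5-[(2S)-5-{[tert-butyl(dimethyl)silyl]oxy}pentan-2-yl]-6-({[tert-butyl(diphenyl)silyl]oxy}methyl)-4-hydroxy-3a,4,7,7a-tetrahydro-1-benzofuran-2(3H)-one
Product: 24 (3aS,4S,7aR)-5-[(2S)-5-{[tert-butyl(dimethyl)silyl]oxy}pentan-2-yl]-6-({[tert-butyl(diphenyl)silyl]oxy}methyl)-4-hydroxy-3-methylidene-3a,4,7,7a-tetrahydro-1-benzofuran-2(3H)-one, via Mannich base 22 (not isolated), via quaternary ammonium iodide 23 (not isolated)
Conditions: LiN(iPr)2 (2.5 equiv), THF, −78 °C; [CH2=NMe2]I, −78 °C → rt; then MeI, THF/MeOH, rt; then aq. NaHCO3, EtOAc, rt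
Reagents that add atoms: N,N-dimethylmethyleneiminium iodide (Eschenmoser's salt), C=[N+](C)C.[I-]; iodomethane, CI (its methyl group stays only in intermediate 23)
Why: The alkoxide/lactone-enolate dianion is aminomethylated at C8 (Mannich reaction), the amine is quaternised and trimethylamine is lost by E1cB elimination to give the C8=C9 methylene. Enolisation at −78 °C is faster than attack of the C1 alkoxide on C7, and the enolate, once formed, is no longer an acyl acceptor.

Step 13
Reactants: 24 (3aS,4S,7aR)-5-[(2S)-5-{[tert-butyl(dimethyl)silyl]oxy}pentan-2-yl]-6-({[tert-butyl(diphenyl)silyl]oxy}methyl)-4-hydroxy-3-methylidene-3a,4,7,7a-tetrahydro-1-benzofuran-2(3H)-one; 25 2-methylprop-2-enoic anhydride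
Product: 26 (3aR,4S,7aR)-5-[(2S)-5-{[tert-butyl(dimethyl)silyl]oxy}pentan-2-yl]-6-({[tert-butyl(diphenyl)silyl]oxy}methyl)-3-methylidene-2-oxo-2,3,3a,4,7,7a-hexahydro-1-benzofuran-4-yl 2-methylprop-2-enoate
Conditions: 25 (3 equiv), Et3N, DMAP, CH2Cl2, 0 °C → rt
Reagents that add atoms: none
Why: DMAP-catalysed acyl transfer to the hindered secondary allylic alcohol with retention at C1; the conditions are non-nucleophilic enough for the methylene lactone.

Step 14
Reactants: 26 (3aR,4S,7aR)-5-[(2S)-5-{[tert-butyl(dimethyl)silyl]oxy}pentan-2-yl]-6-({[tert-butyl(diphenyl)silyl]oxy}methyl)-3-methylidene-2-oxo-2,3,3a,4,7,7a-hexahydro-1-benzofuran-4-yl 2-methylprop-2-enoate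
Product: 27 (3aR,4S,7aR)-6-(hydroxymethyl)-5-[(2S)-5-hydroxypentan-2-yl]-3-methylidene-2-oxo-2,3,3a,4,7,7a-hexahydro-1-benzofuran-4-yl 2-methylprop-2-enoate
Conditions: HF·pyridine, pyridine/THF, 0 °C → rt
Reagents that add atoms: none
Why: Fluoride-mediated cleavage of both primary silyl ethers under buffered, weakly acidic conditions that should leave the methacrylate and the methylene lactone untouched. C1–O and C10–O are trans across C2=C3, so acyl migration is not possible.

## Compound list

1 | (4R)-4-{[tert-butyl(dimethyl)silyl]oxy}cyclopent-2-en-1-one | O=C1C=C[C@H](O[Si](C)(C)C(C)(C)C)C1 | starting material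
2 | (chloromethyl)dimethyl(propan-2-yloxy)silane | ClC[Si](C)(C)OC(C)C | starting material
3 | {[dimethyl(propan-2-yloxy)silyl]methyl}magnesium chloride | Cl[Mg]C[Si](C)(C)OC(C)C | intermediate (not isolated)
4 | (1S,4R)-4-{[tert-butyl(dimethyl)silyl]oxy}-1-{[dimethyl(propan-2-yloxy)silyl]methyl}cyclopent-2-en-1-ol | O[C@]1(C[Si](C)(C)OC(C)C)C=C[C@H](O[Si](C)(C)C(C)(C)C)C1 | intermediate (not isolated)
5 | (1S,4R)-4-{[tert-butyl(dimethyl)silyl]oxy}-1-(hydroxymethyl)cyclopent-2-en-1-ol | O[C@]1(CO)C=C[C@H](O[Si](C)(C)C(C)(C)C)C1 | intermediate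
6 | (1S,4R)-4-{[tert-butyl(dimethyl)silyl]oxy}-1-({[tert-butyl(diphenyl)silyl]oxy}methyl)cyclopent-2-en-1-ol | O[C@]1(CO[Si](c2ccccc2)(c2ccccc2)C(C)(C)C)C=C[C@H](O[Si](C)(C)C(C)(C)C)C1 | intermediate
7 | 1-{[(1S,4R)-4-{[tert-butyl(dimethyl)silyl]oxy}-1-({[tert-butyl(diphenyl)silyl]oxy}methyl)cyclopent-2-en-1-yl]oxy}-N,N-dimethylethen-1-amine | C=C(N(C)C)O[C@]1(CO[Si](c2ccccc2)(c2ccccc2)C(C)(C)C)C=C[C@H](O[Si](C)(C)C(C)(C)C)C1 | intermediate (not isolated)
8 | 2-[(1S,5R)-5-{[tert-butyl(dimethyl)silyl]oxy}-3-({[tert-butyl(diphenyl)silyl]oxy}methyl)cyclopent-2-en-1-yl]-N,N-dimethylacetamide | CN(C)C(=O)C[C@H]1C=C(CO[Si](c2ccccc2)(c2ccccc2)C(C)(C)C)C[C@H]1O[Si](C)(C)C(C)(C)C | intermediate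
9 | bromoform (tribromomethane) | BrC(Br)Br | starting material
10 | 2-[(1S,2S,3R,5R)-6,6-dibromo-3-{[tert-butyl(dimethyl)silyl]oxy}-5-({[tert-butyl(diphenyl)silyl]oxy}methyl)bicyclo[3.1.0]hexan-2-yl]-N,N-dimethylacetamide | CC(C)(C)[Si](c1ccccc1)(c1ccccc1)OC[C@@]12C[C@@H](O[Si](C)(C)C(C)(C)C)[C@@H](CC(=O)N(C)C)[C@@H]1C2(Br)Br | intermediate
11 | 2-[(1S,2S,3R,5R)-6,6-dibromo-5-({[tert-butyl(diphenyl)silyl]oxy}methyl)-3-hydroxybicyclo[3.1.0]hexan-2-yl]-N,N-dimethylacetamide | CC(C)(C)[Si](c1ccccc1)(c1ccccc1)OC[C@@]12C[C@@H](O)[C@@H](CC(=O)N(C)C)[C@@H]1C2(Br)Br | intermediate (not isolated)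
12 | gem-dibromocyclopropane lactone: 6,6-dibromo-5-({[tert-butyl(diphenyl)silyl]oxy}methyl)bicyclo[3.1.0]hexane with a γ-lactone cis-fused across C2–C3, lactone anti to the CBr2 bridge | CC(C)(C)[Si](c1ccccc1)(c1ccccc1)OC[C@@]12C[C@H]3OC(=O)C[C@H]3[C@@H]1C2(Br)Br | intermediate
13 | (3aS,4S,7aR)-5-bromo-6-({[tert-butyl(diphenyl)silyl]oxy}methyl)-4-hydroxy-3a,4,7,7a-tetrahydro-1-benzofuran-2(3H)-one | O[C@@H]1C(Br)=C(CO[Si](c2ccccc2)(c2ccccc2)C(C)(C)C)C[C@H]2OC(=O)C[C@@H]12 | intermediate
14 | pent-3-yn-1-ol | CC#CCCO | starting material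
15 | tert-butyl(dimethyl)(pent-3-yn-1-yloxy)silane | CC#CCCO[Si](C)(C)C(C)(C)C | intermediate
16 | chloridobis(cyclopentadienyl)[(2E)-5-{[tert-butyl(dimethyl)silyl]oxy}pent-2-en-2-yl]zirconium (zirconium trans to the chain) | Cl[Zr](C1C=CC=C1)(C1C=CC=C1)/C(C)=C/CCO[Si](C)(C)C(C)(C)C | intermediate (not isolated)
17 | tert-butyl{[(3E)-4-iodopent-3-en-1-yl]oxy}dimethylsilane | I/C(C)=C/CCO[Si](C)(C)C(C)(C)C | intermediate
18 | [(2Z)-5-{[tert-butyl(dimethyl)silyl]oxy}pent-2-en-2-yl]lithium (lithium trans to the chain) | [Li]/C(C)=C/CCO[Si](C)(C)C(C)(C)C | intermediate (not isolated)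
19 | tert-butyl(dimethyl){[(3Z)-4-(4,4,5,5-tetramethyl-1,3,2-dioxaborolan-2-yl)pent-3-en-1-yl]oxy}silane (boron trans to the chain) | CC1(C)OB(OC1(C)C)/C(C)=C/CCO[Si](C)(C)C(C)(C)C | intermediate
20 | (3aS,4S,7aR)-5-[(2E)-5-{[tert-butyl(dimethyl)silyl]oxy}pent-2-en-2-yl]-6-({[tert-butyl(diphenyl)silyl]oxy}methyl)-4-hydroxy-3a,4,7,7a-tetrahydro-1-benzofuran-2(3H)-one | O[C@@H]1C(/C(C)=C/CCO[Si](C)(C)C(C)(C)C)=C(CO[Si](c2ccccc2)(c2ccccc2)C(C)(C)C)C[C@H]2OC(=O)C[C@@H]12 | intermediate
21 | (3aS,4S,7aR)-5-[(2S)-5-{[tert-butyl(dimethyl)silyl]oxy}pentan-2-yl]-6-({[tert-butyl(diphenyl)silyl]oxy}methyl)-4-hydroxy-3a,4,7,7a-tetrahydro-1-benzofuran-2(3H)-one | O[C@@H]1C([C@@H](C)CCCO[Si](C)(C)C(C)(C)C)=C(CO[Si](c2ccccc2)(c2ccccc2)C(C)(C)C)C[C@H]2OC(=O)C[C@@H]12 | intermediate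
22 | 3-[(dimethylamino)methyl] derivative of 21 (position 3 is C8, configuration open) | O[C@@H]1C([C@@H](C)CCCO[Si](C)(C)C(C)(C)C)=C(CO[Si](c2ccccc2)(c2ccccc2)C(C)(C)C)C[C@H]2OC(=O)C(CN(C)C)[C@@H]12 | intermediate (not isolated)
23 | 3-[(trimethylammonio)methyl] iodide derived from 22 (C8 configuration open) | O[C@@H]1C([C@@H](C)CCCO[Si](C)(C)C(C)(C)C)=C(CO[Si](c2ccccc2)(c2ccccc2)C(C)(C)C)C[C@H]2OC(=O)C(C[N+](C)(C)C)[C@@H]12.[I-] | intermediate (not isolated)
24 | (3aS,4S,7aR)-5-[(2S)-5-{[tert-butyl(dimethyl)silyl]oxy}pentan-2-yl]-6-({[tert-butyl(diphenyl)silyl]oxy}methyl)-4-hydroxy-3-methylidene-3a,4,7,7a-tetrahydro-1-benzofuran-2(3H)-one | O[C@@H]1C([C@@H](C)CCCO[Si](C)(C)C(C)(C)C)=C(CO[Si](c2ccccc2)(c2ccccc2)C(C)(C)C)C[C@H]2OC(=O)C(=C)[C@@H]12 | intermediate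
25 | 2-methylprop-2-enoic anhydride (methacrylic anhydride) | CC(=C)C(=O)OC(=O)C(C)=C | starting material
26 | (3aR,4S,7aR)-5-[(2S)-5-{[tert-butyl(dimethyl)silyl]oxy}pentan-2-yl]-6-({[tert-butyl(diphenyl)silyl]oxy}methyl)-3-methylidene-2-oxo-2,3,3a,4,7,7a-hexahydro-1-benzofuran-4-yl 2-methylprop-2-enoate | C=C(C)C(=O)O[C@@H]1C([C@@H](C)CCCO[Si](C)(C)C(C)(C)C)=C(CO[Si](c2ccccc2)(c2ccccc2)C(C)(C)C)C[C@H]2OC(=O)C(=C)[C@@H]12 | intermediate
27 | (3aR,4S,7aR)-6-(hydroxymethyl)-5-[(2S)-5-hydroxypentan-2-yl]-3-methylidene-2-oxo-2,3,3a,4,7,7a-hexahydro-1-benzofuran-4-yl 2-methylprop-2-enoate | C=C(C)C(=O)O[C@@H]1C([C@@H](C)CCCO)=C(CO)C[C@H]2OC(=O)C(=C)[C@@H]12 | target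

## Step count and least certain steps

Total step count: 14 (11 on the main line, 3 for boronate 19). Longest linear sequence: 11 steps (steps 1–6 and 10–14).

**Step 6 (key step).** Water may capture the allyl cation at the tertiary terminus C3 or from the concave face, or the cation may lose a proton to give a bromodiene. The charge is larger at the more substituted end, and the facial bias comes from a single substituent on C6. The fallback sets out from 12 and returns at 13. The silver-mediated opening is run as before and the crude product, which would then contain the C1-epimeric bromo alcohol F1 and the C3 tertiary allylic alcohol F2 beside 13, is oxidised as a whole with pyridinium chlorochromate (C5H5NH)[CrO3Cl] in CH2Cl2. The secondary alcohols are oxidised directly and the tertiary one by Babler–Dauben 1,3-oxidative transposition, so all three converge on the 2-bromo enone F3. Corey–Bakshi–Shibata reduction of F3 [(R)-2-methyl-CBS-oxazaborolidine, catecholborane, toluene, −78 °C, the bromoalkenyl carbon C2 acting as the large group] then sets C1 by reagent control and gives 13.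

**Step 11.** Hydrogen may be delivered to the other face of C1′ if the reactive rotamer is not the one assumed. The twisted diene may be reduced 1,4, or the hindered alkene may react slowly while the allylic alcohol isomerises. The fallback sets out from 13 and returns at 21, using the isomeric 1,1-disubstituted alkene, which is more reactive and gives the opposite C1′ configuration for the same mode of delivery. Commercial pent-4-yn-1-ol (C#CCCCO) is hydrobrominated in the Markovnikov sense (Et4N[HBr2], CH2Cl2, 40 °C) to 4-bromopent-4-en-1-ol F4. This is silylated (TBSCl, imidazole) to the bromoalkene silyl ether F5 and borylated (Miyaura borylation: B2pin2, PdCl2(PPh3)2, PPh3, KOPh, toluene, 50 °C) to the 2-alkenylboronate F6. Coupling with 13 under the conditions of step 10 gives the exocyclic-methylene diene F7, and hydroxyl-directed hydrogenation with [Rh(nbd)(dppb)]BF4 and H2 leads to 21.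

**Step 10.** Oxidative addition and transmetalation at the tetrasubstituted bromide may be slow, so that protodeboronation of 19 competes. The aqueous base may open the lactone or move it from C5–O to the free C1–O. The fallback sets out from 17 and returns at 20. Alkenyllithium 18 is quenched with Bu3SnCl to give the alkenylstannane F8, which is coupled with 13 under base-free Stille conditions (Pd(PPh3)4, CuI, CsF, DMF, 45 °C).

**Step 5.** The amide-to-lactone exchange may remain incomplete at a temperature low enough to keep the strained dibromocyclopropane from ionising, or the TBDPS ether may be lost on prolonged acid treatment. The fallback sets out from 8 and returns at 12, reversing the order of the two operations. Acid at 50 °C (1 M aq. HCl/THF), now without a cyclopropane present, converts 8 through the hydroxy amide F9 into the bicyclic alkene lactone F10. Dibromocarbene from 9 (50% aq. NaOH, BnEt3NCl, CH2Cl2, 0 °C) is then added to the convex face, and acidification to pH 3 recloses any lactone opened by hydroxide.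

**Step 12.** The C1 alkoxide may attack C7 before the enolate forms, moving the lactone to C1–O, and aminomethylation may occur on oxygen or revert. The fallback sets out from 21 and returns at 24 and avoids the lithium dianion. Carboxylation with MeOMgOCO2Me (methyl magnesium carbonate) in DMF at 120 °C gives the α-carboxy lactone F11 as its magnesium chelate, and decarboxylative Mannich methylenation (aq. HCHO, Et2NH, NaOAc, AcOH, rt) gives 24.

## Further compounds

F1 | step 6 | (3aS,4R,7aR)-5-bromo-6-({[tert-butyl(diphenyl)silyl]oxy}methyl)-4-hydroxy-3a,4,7,7a-tetrahydro-1-benzofuran-2(3H)-one (C1 epimer of 13) | O[C@H]1C(Br)=C(CO[Si](c2ccccc2)(c2ccccc2)C(C)(C)C)C[C@H]2OC(=O)C[C@@H]12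
F2 | step 6 | 5-bromo-6-({[tert-butyl(diphenyl)silyl]oxy}methyl)-6-hydroxy-3a,6,7,7a-tetrahydro-1-benzofuran-2(3H)-one (C3 tertiary alcohol, cis-fused, C3 configuration open) | OC1(CO[Si](c2ccccc2)(c2ccccc2)C(C)(C)C)C[C@H]2OC(=O)C[C@H]2C=C1Br
F3 | step 6 | (3aR,7aR)-5-bromo-6-({[tert-butyl(diphenyl)silyl]oxy}methyl)-3a,7a-dihydro-1-benzofuran-2,4(3H,7H)-dione (cis-fused 2-bromo enone) | O=C1C(Br)=C(CO[Si](c2ccccc2)(c2ccccc2)C(C)(C)C)C[C@H]2OC(=O)C[C@@H]12
F4 | step 11 | 4-bromopent-4-en-1-ol | C=C(Br)CCCO
F5 | step 11 | [(4-bromopent-4-en-1-yl)oxy](tert-butyl)dimethylsilane | C=C(Br)CCCO[Si](C)(C)C(C)(C)C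
F6 | step 11 | tert-butyl(dimethyl){[4-(4,4,5,5-tetramethyl-1,3,2-dioxaborolan-2-yl)pent-4-en-1-yl]oxy}silane | C=C(CCCO[Si](C)(C)C(C)(C)C)B1OC(C)(C)C(C)(C)O1
F7 | step 11 | (3aS,4S,7aR)-5-(5-{[tert-butyl(dimethyl)silyl]oxy}pent-1-en-2-yl)-6-({[tert-butyl(diphenyl)silyl]oxy}methyl)-4-hydroxy-3a,4,7,7a-tetrahydro-1-benzofuran-2(3H)-one | O[C@@H]1C(C(=C)CCCO[Si](C)(C)C(C)(C)C)=C(CO[Si](c2ccccc2)(c2ccccc2)C(C)(C)C)C[C@H]2OC(=O)C[C@@H]12
F8 | step 10 | tributyl[(2E)-5-{[tert-butyl(dimethyl)silyl]oxy}pent-2-en-2-yl]stannane (tin trans to the chain) | CCCC[Sn](CCCC)(CCCC)/C(C)=C/CCO[Si](C)(C)C(C)(C)C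
F9 | step 5 | 2-[(1S,5R)-3-({[tert-butyl(diphenyl)silyl]oxy}methyl)-5-hydroxycyclopent-2-en-1-yl]-N,N-dimethylacetamide | CN(C)C(=O)C[C@H]1C=C(CO[Si](c2ccccc2)(c2ccccc2)C(C)(C)C)C[C@H]1O
F10 | step 5 | (3aS,6aR)-5-({[tert-butyl(diphenyl)silyl]oxy}methyl)-3,3a,6,6a-tetrahydro-2H-cyclopenta[b]furan-2-one | O=C1C[C@H]2C=C(CO[Si](c3ccccc3)(c3ccccc3)C(C)(C)C)C[C@H]2O1
F11 | step 12 | 3-carboxylic acid of 21 (carboxyl on C8, C8 configuration open) | O[C@@H]1C([C@@H](C)CCCO[Si](C)(C)C(C)(C)C)=C(CO[Si](c2ccccc2)(c2ccccc2)C(C)(C)C)C[C@H]2OC(=O)C(C(O)=O)[C@@H]12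
A1 | alternative 1 | C6 S-methyl xanthate of the ring A C5 propargyl ether (C1 triethylsilyl ether, C10 and C4′ TBS ethers, C6 configuration open) | CC[Si](CC)(CC)O[C@@H]1C([C@@H](C)CCCO[Si](C)(C)C(C)(C)C)=C(CO[Si](C)(C)C(C)(C)C)C[C@@H](OCC#C)C1OC(=S)SC
A2 | alternative 1 | cis-fused 3-methylenetetrahydrofuran (C7 as CH2) | CC[Si](CC)(CC)O[C@@H]1C([C@@H](C)CCCO[Si](C)(C)C(C)(C)C)=C(CO[Si](C)(C)C(C)(C)C)C[C@H]2OCC(=C)[C@@H]12
A3 | alternative 2 | E-enal tethered through C4 to the γ-carbon of the butenolide | O=C/C([C@@H](C)CCCO[Si](C)(C)C(C)(C)C)=C(CO[Si](C)(C)C(C)(C)C)\C[C@H]1OC(=O)C=C1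
A4 | alternative 2 | cis-fused C1 enone lactone | O=C1C([C@@H](C)CCCO[Si](C)(C)C(C)(C)C)=C(CO[Si](C)(C)C(C)(C)C)C[C@H]2OC(=O)C[C@@H]12
A5 | alternative 3 | cis-2-ethynyl carbinol carrying the C1 methacrylate | C=C(C)C(=O)O[C@@H]1C([C@@H](C)CCCO[Si](C)(C)C(C)(C)C)=C(CO[Si](C)(C)C(C)(C)C)C[C@@H](O)[C@H]1C#C
A6 | alternative 3 | bis-TBS ether of 27 | C=C(C)C(=O)O[C@@H]1C([C@@H](C)CCCO[Si](C)(C)C(C)(C)C)=C(CO[Si](C)(C)C(C)(C)C)C[C@H]2OC(=O)C(=C)[C@@H]12
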